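The data come from a simulation for an exercise.

Two questions stand on this flask: which species holds the largest share of the electrophile at the end, and how large that share is.

| flask | electrophile | nucleophile | solid base | remark | time |
|---|---|---|---|---|---|
| amber | 0.050 M | 0.67 equiv | 0.30 equiv | run made earlier |  |
| blue | 0.050 M | 1.5 equiv | 0.30 equiv | run made earlier |  |
| teal | 0.075 M | 1 equiv | 0.30 equiv | run made earlier |  |
| flask | 0.050 M | 1.00 equiv | 0.300 equiv |  | 30 min |

| run | time / min | electrophile / % | side product / % | target / % |
|---|---|---|---|---|
| amber | 2.00 | 70.0 | 14.2 | 16.4 |
| amber | 4.00 | 56.2 | 29.0 | 14.6 |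
| amber | 10.0 | 39.3 | 52.9 | 7.2 |
| amber | 25.0 | 25.9 | 71.2 | 3.5 |
| blue | 2.00 | 43.5 | 22.9 | 34.4 |
| blue | 4.00 | 23.2 | 40.1 | 36.0 |
| blue | 10.0 | 5.3 | 60.2 | 34.1 |
| blue | 25.0 | 0.3 | 67.2 | 33.0 |
| teal | 6.00 | 22.9 | 59.8 | 16.8 |
| teal | 12.0 | 11.9 | 76.9 | 11.2 |
| teal | 20.0 | 6.1 | 84.3 | 9.0 |
| teal | 25.0 | 4.0 | 87.4 | 8.3 |

(scatter of a reading: 0.3 percentage points)

* the largest share of what was charged as electrophile, at 30 min belongs to (target / side product / electrophile)
* the largest share itself, whichever of these holds it, in percent of the electrophile charged

- percentages count the electrophile that a species holds: one side product counts as two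
- solid, in amounts per volume of the solution: solid base
- steps thought possible: electrophile + target -> side product; solid base <-> free base; electrophile + nucleophile -> acid set free + target; nucleophile + acid set free <-> protonated nucleophile; acid set free -> by-product carried off; acid set free + free base <-> salt of the base
- at the start none of the solid base is in solution

Let E, T and S be electrophile, target and side product as fractions of the electrophile charged, n the nucleophile charged, and N the free nucleophile on that scale. In the amber run at 10.0 min, the nucleophile consumed, T + S/2, stands at 33.6%, half of the 0.67 equiv charged, and amber still holds 25.9% electrophile at 25.0 min. So early in a run the acid set free ties up a second nucleophile, and N = n − 2T − S as long as the acid stays there. In amber at 25.0 min this balance reads −11.2%, below zero, so by then part of the acid no longer sits on nucleophile, and the balance has stopped holding.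

Target peaks where it is made as fast as it is used. The blue run peaks near 4.00 min, and T/N there reads 0.950: this is s, the selectivity factor, the nucleophile's rate constant over the target's. Both rates carry E, so dividing them removes E and time: dT/dN = T/(2sN) − 0.5. With s taken as 1, this integrates to T = √(nN) − N, and once E is gone, S = 1/n, as far as the balance holds. Blue gives 66.7% against its reading of 67.2%.

For this flask the rule gives 100% with N worn down to nothing, the state in which the amber run left the balance behind, so that figure is not taken and the share must come from a run. Teal has the same equivalents at 1.50 times the concentration, so its second-order steps reach at 20.0 min what this flask reaches at 30 min. Teal there reads 84.3% side product, and that is the reckoning here. The forecast names side product at 83%, between 78% and 87%: “Side product dominates”.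

The flask gives side product at 84.6%.

    electrophile + target → side product (k = 0.130 /M/s)
    solid base ⇌ free base, rate k2*(cs2 - [free base]) while solid is left; crystals form when [free base] > cs2 (solubility = 28.0 mM, k = 0.200 /s)
    electrophile + nucleophile → acid set free + target (k = 0.120 /M/s)
    nucleophile + acid set free ⇌ protonated nucleophile, settled at all times (K = 63000 /M)
    acid set free → by-product carried off (k = 0.0360 /s)
    acid set free + free base ⇌ salt of the base (K = 45.0 /M, k = 0.610 /M/s)

The low solubility of the free base makes no difference to that share, and half of the dissolving is done by 1.56 s. With 7.0% of the nucleophile left and T at 10.3%, sN/T is 0.644, so target in this flask is used faster than it is made. Left until 300 min, this flask holds 90.1% side product, short of the rule's 100%.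

At n = 1.70 equiv the rule gives 58.8%. That neighbour, with 0.013% electrophile left, holds 60.0% side product.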